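**Retrosynthetic overview**

- The strategy rests on C6 of the 1,2-dioxane ring: this peroxy-bearing quaternary carbon carries a methyl and a hexadecyl group of almost equal size, so it is set by C–C bond formation on a planar, methyl-bearing C6 peroxycarbenium ion held inside the cis-fused 1,2-dioxane/γ-lactone bicycle.
- The chain is cut at C2'–C3' (cross-metathesis, then diimide), which leads back to the C6-allyl bicycle; the C6–C1' bond is cut next (SnCl4/allylsilane on the C6 methoxy peroxyketal).
- The bicyclic ketal is opened at the O–C3 bond (peroxy-Michael addition) to a hydroperoxy ketal, which comes from ozonolysis in methanol of a methallyl butenolide.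
- The butenolide comes from a Z-enoate, and that from the ene adduct of methyl pyruvate and isobutene; the adduct supplies C4 (S), the only catalyst-controlled stereocentre, and C3 and C6 are derived from it.
- Ring order: γ-lactone first (step 5), 1,2-dioxane second (step 7); the chain is joined at C6 afterwards (steps 8 to 10).

Key step: step 8

Numbering used below: C1 lactone C=O, C2 CH2, C3 peroxy CH, C4 carbon bearing the lactone oxygen and a methyl, C5 ring CH2, C6 peroxy quaternary carbon, C1' first chain carbon. The target is (3S,4S,6R) in this numbering, which is (3R,4aS,7aS) in the furo[3,2-c][1,2]dioxin names.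

Assumption: the (S,S)-tert-butyl-bis(oxazoline) complex of divalent copper is taken to attack the si face of chelated methyl pyruvate, as it does in its other pyruvate additions, and so to give (S)-3; should the opposite sense be found, the (R,R)-ligand is used. All peroxides are to be handled on small scale, cold and behind a shield.

Step 1
Reactants: 1 methyl pyruvate; 2 isobutene (excess)
Product: 3 methyl (2S)-2-hydroxy-2,4-dimethylpent-4-enoate
Conditions: [Cu((S,S)-t-Bu-box)](SbF6)2 (10 mol %), CH2Cl2, 40 °C, sealed vessel (t-Bu-box = 2,2'-(propane-2,2-diyl)bis[(4S)-4-tert-butyl-4,5-dihydrooxazole])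
Reagents that add atoms: none
Why: Catalytic enantioselective carbonyl-ene reaction, in which pyruvate chelates the divalent copper centre of the C2-symmetric bis(oxazoline) complex and the 1,1-disubstituted alkene attacks the open si face of the ketone, which should give the (S)-tertiary alcohol that becomes C4.

Step 2
Reactants: 3 methyl (2S)-2-hydroxy-2,4-dimethylpent-4-enoate
Product: 4 methyl (2S)-2,4-dimethyl-2-(triethylsilyloxy)pent-4-enoate
Conditions: Et3SiOTf, 2,6-lutidine, CH2Cl2, 0 °C
Reagents that add atoms: triethylsilyl trifluoromethanesulfonate, CC[Si](CC)(CC)OS(=O)(=O)C(F)(F)F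
Why: Silyl ether protection with a silyl triflate and a hindered base silylates the tertiary alcohol where the chloride would be sluggish, and masks the hydroxyl so that the ester can be reduced cleanly in the next step.

Step 3
Reactants: 4 methyl (2S)-2,4-dimethyl-2-(triethylsilyloxy)pent-4-enoate
Product: 5 (2S)-2,4-dimethyl-2-(triethylsilyloxy)pent-4-enal
Conditions: i-Bu2AlH (1.1 equiv), CH2Cl2, −78 °C; MeOH, then aq. potassium sodium tartrate
Reagents that add atoms: none
Why: Partial ester reduction with i-Bu2AlH at −78 °C stops at the aldehyde because the α-silyloxy group stabilises the tetrahedral aluminium hemiacetal until the quench, and the quaternary α-carbon has no hydrogen, so C4 cannot epimerise.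

Step 4
Reactants: 5 (2S)-2,4-dimethyl-2-(triethylsilyloxy)pent-4-enal
Product: 6 methyl (2Z,4S)-4,6-dimethyl-4-(triethylsilyloxy)hepta-2,6-dienoate
Conditions: (CF3CH2O)2P(O)CH2CO2Me, KN(SiMe3)2, 18-crown-6, THF, −78 °C
Reagents that add atoms: methyl bis(2,2,2-trifluoroethyl)phosphonoacetate, COC(=O)CP(=O)(OCC(F)(F)F)OCC(F)(F)F
Why: Still–Gennari variant of the Horner–Wadsworth–Emmons olefination, in which the electron-poor phosphonate under dissociating conditions eliminates rapidly from the kinetic adduct and so should give the Z-enoate needed for lactonisation; the aldehyde is non-enolisable.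

Step 5
Reactants: 6 methyl (2Z,4S)-4,6-dimethyl-4-(triethylsilyloxy)hepta-2,6-dienoate
Product: 8 (5S)-5-methyl-5-(2-methylprop-2-en-1-yl)furan-2(5H)-one, via hydroxy Z-enoate 7 (not isolated)
Conditions: p-TsOH·H2O (cat.), MeOH, 0 °C to rt
Reagents that add atoms: none
Why: Acid-catalysed methanolysis of the triethylsilyl ether frees the tertiary alcohol, which the Z double bond holds next to the ester so that it closes by intramolecular transesterification (lactonisation) to the butenolide, the first ring; the mild acid should leave the 1,1-disubstituted alkene untouched.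

Step 6
Reactants: 8 (5S)-5-methyl-5-(2-methylprop-2-en-1-yl)furan-2(5H)-one
Product: 10 (5S)-5-(2-hydroperoxy-2-methoxypropyl)-5-methylfuran-2(5H)-one (both ketal epimers), via ketone O-oxide 9 (not isolated)
Conditions: O3, CH2Cl2–MeOH, −78 °C, Sudan Red 7B end-point; N2 purge, no reductant
Reagents that add atoms: ozone, [O-][O+]=O; methanol, CO
Why: Criegee ozonolysis in a participating solvent, in which ozone takes the electron-rich 1,1-disubstituted alkene far faster than the conjugated lactone alkene, the primary ozonide should cleave mainly to formaldehyde and the more substituted carbonyl oxide 9, and methanol traps 9 as the α-methoxy hydroperoxide; the ketal centre forms unselectively and is erased in step 8.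

Step 7
Reactants: 10 (5S)-5-(2-hydroperoxy-2-methoxypropyl)-5-methylfuran-2(5H)-one
Product: 11 (4aS,7aS)-3-methoxy-3,4a-dimethyltetrahydro-3H-furo[3,2-c][1,2]dioxin-6(4H)-one (cis-fused 1,2-dioxane/γ-lactone, mixture at the ketal carbon C6)
Conditions: Et2NH (cat.), CF3CH2OH, rt
Reagents that add atoms: none
Why: Intramolecular peroxy-Michael addition (6-exo-trig) of the hydroperoxide to the butenolide β-carbon C3 closes the 1,2-dioxane ring, and because the tether from C4 can only reach the same face of the lactone the ring fusion is cis and C3 is set (S) by C4.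

Step 8
Reactants: 11 (4aS,7aS)-3-methoxy-3,4a-dimethyltetrahydro-3H-furo[3,2-c][1,2]dioxin-6(4H)-one; 12 allyltrimethylsilane
Product: 14 (3R,4aS,7aS)-3-allyl-3,4a-dimethyltetrahydro-3H-furo[3,2-c][1,2]dioxin-6(4H)-one, via peroxycarbenium ion 13 (not isolated)
Conditions: 12 (3 equiv), SnCl4 (1.2 equiv), CH2Cl2, −78 °C; aq. NaHCO3 quench at −78 °C
Reagents that add atoms: none
Why: SnCl4 removes the C6 methoxy group from either ketal epimer to give the same cyclic peroxycarbenium ion 13, which the allylsilane captures in a Hosomi–Sakurai-type SE2' addition, with the silyl group then lost to methoxide; this is the established Lewis-acid allylation of 3-alkoxy-1,2-dioxanes and 1,2-dioxolanes at ketal carbons. No ring is closed: the step forms only the C6–C1' bond and creates the C6 stereocentre. The cation should sit in the half-chair with the C4 lactone oxygen pseudoaxial (electrostatic preference of a β-acyloxy group) and the C4 methyl and C3–C2 arm pseudoequatorial, and axial attack on the face that leads directly to a chair places the allyl group syn to the C4–O bond and C2 and anti to the C4 methyl, which is (R) at C6. The selectivity needed is facial selectivity at C6, and the cis-fused lactone secures it, because chair-forming attack on the opposite face must go through the other half-chair, with the C4 methyl and C2 arm axial and a 1,3-diaxial methyl in the path of the nucleophile. Working at −78 °C should keep O–O heterolysis slower than C–O ionisation, and the lactone is inert to the allylsilane.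

Step 9
Reactants: 14 (3R,4aS,7aS)-3-allyl-3,4a-dimethyltetrahydro-3H-furo[3,2-c][1,2]dioxin-6(4H)-one; 15 1-pentadecene (4 equiv)
Product: 16 (3R,4aS,7aS)-3-(hexadec-2-en-1-yl)-3,4a-dimethyltetrahydro-3H-furo[3,2-c][1,2]dioxin-6(4H)-one (E/Z mixture)
Conditions: second-generation Grubbs catalyst (H2IMes)(PCy3)Cl2Ru=CHPh (5 mol %), CH2Cl2, 40 °C
Reagents that add atoms: none
Why: Olefin cross-metathesis between two unhindered terminal (type 1) alkenes is driven by loss of ethylene and by the excess of 15; ruthenium alkylidenes tolerate dialkyl peroxides and lactones, and the alkene geometry does not matter because the double bond is reduced next.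

Step 10
Reactants: 16 (3R,4aS,7aS)-3-(hexadec-2-en-1-yl)-3,4a-dimethyltetrahydro-3H-furo[3,2-c][1,2]dioxin-6(4H)-one
Product: 17 (3R,4aS,7aS)-3-hexadecyl-3,4a-dimethyltetrahydro-3H-furo[3,2-c][1,2]dioxin-6(4H)-one (target)
Conditions: KO2CN=NCO2K (excess, in portions), AcOH, CH2Cl2–MeOH, 0 °C to rt
Reagents that add atoms: none
Why: Diimide reduction, in which diimide generated in the flask from potassium azodicarboxylate and acetic acid transfers H2 concertedly to the non-polar C=C and should leave the O–O bond and the lactone untouched, unlike hydrogenation over a metal; the acidic medium avoids base-induced opening of the β-peroxy lactone.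

**Compound list**

1 | methyl pyruvate | CC(=O)C(=O)OC | starting material
2 | isobutene | C=C(C)C | starting material
3 | methyl (2S)-2-hydroxy-2,4-dimethylpent-4-enoate | C=C(C)C[C@](C)(O)C(=O)OC | intermediate
4 | methyl (2S)-2,4-dimethyl-2-(triethylsilyloxy)pent-4-enoate | C=C(C)C[C@](C)(O[Si](CC)(CC)CC)C(=O)OC | intermediate
5 | (2S)-2,4-dimethyl-2-(triethylsilyloxy)pent-4-enal | C=C(C)C[C@](C)(O[Si](CC)(CC)CC)C=O | intermediate
6 | methyl (2Z,4S)-4,6-dimethyl-4-(triethylsilyloxy)hepta-2,6-dienoate | C=C(C)C[C@](C)(O[Si](CC)(CC)CC)/C=C\C(=O)OC | intermediate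
7 | methyl (2Z,4S)-4-hydroxy-4,6-dimethylhepta-2,6-dienoate | C=C(C)C[C@](C)(O)/C=C\C(=O)OC | intermediate (not isolated)
8 | (5S)-5-methyl-5-(2-methylprop-2-en-1-yl)furan-2(5H)-one | C=C(C)C[C@]1(C)OC(=O)C=C1 | intermediate
9 | ketone O-oxide (carbonyl oxide) of the side chain of 8 | C[C+](O[O-])C[C@]1(C)OC(=O)C=C1 | intermediate (not isolated)
10 | (5S)-5-(2-hydroperoxy-2-methoxypropyl)-5-methylfuran-2(5H)-one, both ketal epimers | COC(C)(OO)C[C@]1(C)OC(=O)C=C1 | intermediate
11 | (4aS,7aS)-3-methoxy-3,4a-dimethyltetrahydro-3H-furo[3,2-c][1,2]dioxin-6(4H)-one, mixture at C6 | COC1(C)C[C@]2(C)OC(=O)C[C@@H]2OO1 | intermediate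
12 | allyltrimethylsilane | C=CC[Si](C)(C)C | starting material
13 | bicyclic C6 peroxycarbenium ion | C[C+]1C[C@]2(C)OC(=O)C[C@@H]2OO1 | intermediate (not isolated)
14 | (3R,4aS,7aS)-3-allyl-3,4a-dimethyltetrahydro-3H-furo[3,2-c][1,2]dioxin-6(4H)-one | C=CC[C@]1(C)C[C@]2(C)OC(=O)C[C@@H]2OO1 | intermediate
15 | 1-pentadecene | C=CCCCCCCCCCCCCC | starting material
16 | (3R,4aS,7aS)-3-(hexadec-2-en-1-yl)-3,4a-dimethyltetrahydro-3H-furo[3,2-c][1,2]dioxin-6(4H)-one, E/Z mixture (E isomer drawn) | CCCCCCCCCCCCC/C=C/C[C@]1(C)C[C@]2(C)OC(=O)C[C@@H]2OO1 | intermediate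
17 | (3R,4aS,7aS)-3-hexadecyl-3,4a-dimethyltetrahydro-3H-furo[3,2-c][1,2]dioxin-6(4H)-one | CCCCCCCCCCCCCCCC[C@]1(C)C[C@]2(C)OC(=O)C[C@@H]2OO1 | target

Total step count: 10. Longest linear sequence: 10 steps (from 1 and 2).

**Steps most likely to fail**

Step 8. Facial selectivity at C6 may erode, because axial attack on the favoured half-chair develops a 1,3-diaxial contact between the incoming allyl group and the C4 oxygen, so part of the reaction may run through the other half-chair; SnCl4 may also ionise the ring O–C6 bond or the O–O bond instead of expelling methoxide. The fallback sets out from 8 and comes back at 17, and it settles C6 by separation instead of induction. Cross-metathesis of 8 with 1-heptadecene (second-generation Hoveyda–Grubbs catalyst, excess alkene) would give the trisubstituted alkene (5S)-5-methyl-5-(2-methyloctadec-2-en-1-yl)furan-2(5H)-one F1. Mukaiyama–Isayama hydroperoxysilylation (Co(thd)2, bis(2,2,6,6-tetramethylheptane-3,5-dionato)cobalt, O2, Et3SiH, ClCH2CH2Cl) should take the electron-rich alkene in preference to the lactone alkene and place the peroxy group on the tertiary carbon, giving (5S)-5-methyl-5-[2-methyl-2-(triethylsilylperoxy)octadecyl]furan-2(5H)-one F2 as both C6 epimers. HCl (cat.) in MeOH would free the hydroperoxide (5S)-5-(2-hydroperoxy-2-methyloctadecyl)-5-methylfuran-2(5H)-one F3. Et2NH in CF3CH2OH would then close the dioxane ring to 17 and its C6 epimer (3S,4aS,7aS)-3-hexadecyl-3,4a-dimethyltetrahydro-3H-furo[3,2-c][1,2]dioxin-6(4H)-one F4, which are separated by chromatography. The chain is saturated before the peroxide exists, so steps 9 and 10 are not needed.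

Step 6. The primary ozonide may cleave in the other direction (methyl ketone plus formaldehyde O-oxide), ozone may attack the lactone alkene, or the hydroperoxy ketal may be lost on isolation. The fallback sets out from 8 and comes back at 10. Lemieux–Johnson cleavage (OsO4 cat., NaIO4, 2,6-lutidine, dioxane–H2O) would give the methyl ketone (5S)-5-methyl-5-(2-oxopropyl)furan-2(5H)-one F5. Acid-catalysed peroxyketalisation of F5 with urea–hydrogen peroxide and Sc(OTf)3 (cat.) in MeOH would then give 10, so the hydroperoxy ketal is built from the ketone and not from a carbonyl oxide.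

Step 4. Addition to the hindered α-quaternary aldehyde may be slow and Z-selectivity may leak to the E-enoate, which cannot lactonise. The fallback sets out from 5 and comes back at 6, and it fixes the geometry by syn-hydrogenation instead of olefination kinetics. Ohira–Bestmann homologation of 5 (dimethyl (1-diazo-2-oxopropyl)phosphonate, K2CO3, MeOH) would give the alkyne (4S)-2,4-dimethyl-4-(triethylsilyloxy)hex-1-en-5-yne F6. Deprotonation with n-BuLi and acylation with methyl chloroformate (THF, −78 °C) would give the ynoate methyl (4S)-4,6-dimethyl-4-(triethylsilyloxy)hept-6-en-2-ynoate F7. Semi-hydrogenation of F7 (H2, Pd/CaCO3 poisoned with Pb(OAc)2, quinoline) would then give 6.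

**Further compounds**

F1 | step 8 | (5S)-5-methyl-5-(2-methyloctadec-2-en-1-yl)furan-2(5H)-one, E/Z mixture | CCCCCCCCCCCCCCCC=C(C)C[C@]1(C)OC(=O)C=C1
F2 | step 8 | (5S)-5-methyl-5-[2-methyl-2-(triethylsilylperoxy)octadecyl]furan-2(5H)-one, both C6 epimers | CCCCCCCCCCCCCCCCC(C)(OO[Si](CC)(CC)CC)C[C@]1(C)OC(=O)C=C1
F3 | step 8 | (5S)-5-(2-hydroperoxy-2-methyloctadecyl)-5-methylfuran-2(5H)-one, both C6 epimers | CCCCCCCCCCCCCCCCC(C)(OO)C[C@]1(C)OC(=O)C=C1
F4 | step 8 | (3S,4aS,7aS)-3-hexadecyl-3,4a-dimethyltetrahydro-3H-furo[3,2-c][1,2]dioxin-6(4H)-one (C6 epimer of 17) | CCCCCCCCCCCCCCCC[C@@]1(C)C[C@]2(C)OC(=O)C[C@@H]2OO1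
F5 | step 6 | (5S)-5-methyl-5-(2-oxopropyl)furan-2(5H)-one | CC(=O)C[C@]1(C)OC(=O)C=C1
F6 | step 4 | (4S)-2,4-dimethyl-4-(triethylsilyloxy)hex-1-en-5-yne | C=C(C)C[C@](C)(O[Si](CC)(CC)CC)C#C
F7 | step 4 | methyl (4S)-4,6-dimethyl-4-(triethylsilyloxy)hept-6-en-2-ynoate | C=C(C)C[C@](C)(O[Si](CC)(CC)CC)C#CC(=O)OC
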